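Assumption: C-numbers in the text follow the cembrane skeleton of the target (C1 carries isopropyl, C1=C2–C3=C4 is the diene, C7 carries OAc, C8–O–C11 is the tetrahydrofuran, C12 is the tertiary carbinol), which makes the target (1E,3E,7R,8S,11R,12S); locants inside compound names are those of each name.

**Retrosynthetic overview**
- The acetate comes last, by selective acylation of the secondary C7 hydroxyl of the macrocyclic diol.
- The 14-membered ring and the C1=C2 bond of the diene are made together by an intramolecular titanium-mediated keto–enal coupling (McMurry) of an acyclic C1 isopropyl ketone / C2 enal.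
- The keto–enal comes from a tetrahydrofuran γ-lactone: isopropyllithium opens the lactone to the C1 ketone and frees the C12 carbinol.
- The tetrahydrofuran lactone comes from an acyclic bis-epoxide by one acid-triggered, ester-terminated epoxide-opening cascade that fixes C7, C8, C11 and C12; the bis-epoxide comes from a double Shi epoxidation of a farnesol-derived triene ester.
- Ring order: γ-lactone (temporary), then tetrahydrofuran, then the 14-membered carbocycle.

**Route**

Step 1
Reactants: 1 (2E,6E)-farnesol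
Product: 2 (2E,6E)-farnesyl pivalate
Conditions: PivCl, pyridine, DMAP (cat.), CH2Cl2, 0 °C to rt
Reagents that add atoms: pivaloyl chloride, CC(C)(C)C(=O)Cl
Why: Acylation of the primary allylic alcohol (nucleophilic acyl substitution) gives an ester that has no α-hydrogens, resists ester enolates at low temperature and inductively deactivates the C3=C4 alkene toward the later electrophilic epoxidation.

Step 2
Reactants: 2 (2E,6E)-farnesyl pivalate
Product: 3 (2E,6E,10E)-12-hydroxy-3,7,11-trimethyldodeca-2,6,10-trien-1-yl pivalate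
Conditions: SeO2 (cat.), tBuOOH, salicylic acid (cat.), CH2Cl2, rt
Reagents that add atoms: tert-butyl hydroperoxide, CC(C)(C)OO (terminal oxidant); selenium dioxide, O=[Se]=O (catalytic oxygen carrier)
Why: Selenium dioxide allylic oxidation attacks the most electron-rich, terminal trisubstituted alkene and hydroxylates its E-methyl group (C13) with retention of the E geometry, as is standard for farnesyl and geranyl esters.

Step 3
Reactants: 3 (2E,6E,10E)-12-hydroxy-3,7,11-trimethyldodeca-2,6,10-trien-1-yl pivalate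
Product: 4 (2E,6E,10E)-12-bromo-3,7,11-trimethyldodeca-2,6,10-trien-1-yl pivalate
Conditions: CBr4, PPh3, CH2Cl2, 0 °C
Reagents that add atoms: carbon tetrabromide, BrC(Br)(Br)Br
Why: Appel bromination replaces the primary allylic hydroxyl by SN2 without allylic transposition or loss of alkene geometry.

Step 4
Reactants: 4 (2E,6E,10E)-12-bromo-3,7,11-trimethyldodeca-2,6,10-trien-1-yl pivalate; 5 tert-butyl acetate
Product: 7 tert-butyl (4E,8E,12E)-4,8,12-trimethyl-14-(pivaloyloxy)tetradeca-4,8,12-trienoate, via lithium enolate of tert-butyl acetate 6 (not isolated)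
Conditions: LiN(iPr)2, THF, −78 °C; then 4, DMPU, −78 to −30 °C
Reagents that add atoms: none
Why: Ester enolate alkylation (SN2 at the primary allylic bromide) adds C14 and C1 as a tert-butyl ester placed to act later as the internal nucleophile, while the hindered, non-enolisable pivalate is left alone at low temperature.

Step 5
Reactants: 7 tert-butyl (4E,8E,12E)-4,8,12-trimethyl-14-(pivaloyloxy)tetradeca-4,8,12-trienoate
Product: 10 tert-butyl (4R,5R,8R,9R,12E)-4,5:8,9-diepoxy-4,8,12-trimethyl-14-(pivaloyloxy)tetradec-12-enoate, via 4,5-monoepoxide 8 (not isolated), via 8,9-monoepoxide 9 (not isolated)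
Conditions: 1,2:4,5-di-O-isopropylidene-β-D-erythro-2,3-hexodiulo-2,6-pyranose (D-fructose-derived Shi ketone, 0.6 equiv), KHSO5 (as 2KHSO5·KHSO4·K2SO4), K2CO3, Bu4NHSO4 (cat.), MeCN/CH2(OMe)2/aq. Na2B4O7 buffer, pH 10.5, 0 °C
Reagents that add atoms: potassium peroxymonosulfate KHSO5, [K+].[O-]S(=O)(=O)OO
Why: Shi asymmetric epoxidation transfers oxygen from KHSO5 through the chiral ketone to the same enantioface of each isolated E-trisubstituted alkene (spiro transition state), giving R,R configuration at both epoxides (the future C11/C12 and C7/C8), while the alkene flanked by the electron-withdrawing pivaloyloxymethyl group reacts much more slowly.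

Step 6
Reactants: 10 tert-butyl (4R,5R,8R,9R,12E)-4,5:8,9-diepoxy-4,8,12-trimethyl-14-(pivaloyloxy)tetradec-12-enoate
Product: 12 (5S)-5-[(2R,5S)-5-[(1R,4E)-1-hydroxy-4-methyl-6-(pivaloyloxy)hex-4-en-1-yl]-5-methyloxolan-2-yl]-5-methyloxolan-2-one, via hydroxy epoxy lactone 11 (not isolated)
Conditions: (+)-camphorsulfonic acid (10 mol%), CH2Cl2, 0 °C to rt
Reagents that add atoms: none
Why: In this acid-triggered epoxide-opening cascade the tert-butyl ester carbonyl opens the activated epoxide at tertiary C12 (5-exo, inversion, isobutene lost) to lactone 11, whose freed C11 hydroxyl opens the second epoxide at tertiary C8 (5-exo, inversion), so C7 and C11 keep and C8 and C12 invert their epoxide configurations, giving 7R,8S,11R,12S and a cis-2,5-disubstituted tetrahydrofuran.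

Step 7
Reactants: 12 (5S)-5-[(2R,5S)-5-[(1R,4E)-1-hydroxy-4-methyl-6-(pivaloyloxy)hex-4-en-1-yl]-5-methyloxolan-2-yl]-5-methyloxolan-2-one
Product: 14 (2E,6R)-6-hydroxy-6-[(2S,5R)-5-[(2S)-2-hydroxy-6-methyl-5-oxoheptan-2-yl]-2-methyloxolan-2-yl]-3-methylhex-2-en-1-yl pivalate, via dilithium lactolate 13 (not isolated)
Conditions: iPrLi (2.3 equiv), THF, −78 °C; then AcOH, −78 °C
Reagents that add atoms: isopropyllithium, [Li]C(C)C
Why: After deprotonation of the C7 hydroxyl, organolithium mono-addition to the γ-lactone stops at the tetrahedral lactolate 13, which is stable at −78 °C and gives the C1 isopropyl ketone and the free C12 carbinol on cold protonation; the far more hindered pivalate is not attacked and no stereocentre is touched.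

Step 8
Reactants: 14 (2E,6R)-6-hydroxy-6-[(2S,5R)-5-[(2S)-2-hydroxy-6-methyl-5-oxoheptan-2-yl]-2-methyloxolan-2-yl]-3-methylhex-2-en-1-yl pivalate
Product: 15 (6S)-6-[(2R,5S)-5-[(1R,4E)-1,6-dihydroxy-4-methylhex-4-en-1-yl]-5-methyloxolan-2-yl]-6-hydroxy-2-methylheptan-3-one
Conditions: NaOMe (cat.), MeOH, 40 °C
Reagents that add atoms: none
Why: Methoxide-catalysed transesterification removes the primary allylic pivalate as methyl pivalate; the hindered ketone, the ether and the carbinol centres (none of them enolisable stereocentres) are unaffected.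

Step 9
Reactants: 15 (6S)-6-[(2R,5S)-5-[(1R,4E)-1,6-dihydroxy-4-methylhex-4-en-1-yl]-5-methyloxolan-2-yl]-6-hydroxy-2-methylheptan-3-one
Product: 16 (2E,6R)-6-hydroxy-6-[(2S,5R)-5-[(2S)-2-hydroxy-6-methyl-5-oxoheptan-2-yl]-2-methyloxolan-2-yl]-3-methylhex-2-enal
Conditions: MnO2 (activated, excess), CH2Cl2, rt
Reagents that add atoms: none
Why: MnO2 oxidises only the allylic alcohol, giving the E-enal without touching the saturated secondary C7 alcohol or the tertiary C12 alcohol.

Step 10
Reactants: 16 (2E,6R)-6-hydroxy-6-[(2S,5R)-5-[(2S)-2-hydroxy-6-methyl-5-oxoheptan-2-yl]-2-methyloxolan-2-yl]-3-methylhex-2-enal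
Product: 18 (1E,3E,7R,8S,11R,12S)-8,11-epoxycembra-1,3-diene-7,12-diol, via macrocyclic 1,2-diolate 17 (not isolated)
Conditions: TiCl3(DME)1.5, Zn(Cu), DME, reflux; 16 added by syringe pump over 30 h (about 1 mM)
Reagents that add atoms: none
Why: In this intramolecular McMurry coupling, low-valent titanium couples the C1 ketone and C2 enal carbonyls to diolate 17 and deoxygenates it, closing the 14-membered ring and creating the C1=C2 bond of the diene in one operation; high dilution favours cyclisation, free hydroxyls are tolerated as titanium alkoxides, the 3E alkene and the four stereocentres are untouched, and the isomer with isopropyl trans to the C3 vinyl carbon (1E) is expected to predominate.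

Step 11
Reactants: 18 (1E,3E,7R,8S,11R,12S)-8,11-epoxycembra-1,3-diene-7,12-diol
Product: 19 (1E,3E,7R,8S,11R,12S)-7-acetoxy-8,11-epoxycembra-1,3-dien-12-ol (target)
Conditions: Ac2O, pyridine, DMAP (cat.), CH2Cl2, 0 °C to rt
Reagents that add atoms: acetic anhydride, CC(=O)OC(C)=O
Why: DMAP-catalysed acylation acetylates the secondary C7 hydroxyl while the tertiary C12 hydroxyl stays free, with retention at C7.

**Compound list**

1 | (2E,6E)-farnesol | CC(C)=CCC/C(C)=C/CC/C(C)=C/CO | starting material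
2 | (2E,6E)-farnesyl pivalate | CC(C)=CCC/C(C)=C/CC/C(C)=C/COC(=O)C(C)(C)C | intermediate
3 | (2E,6E,10E)-12-hydroxy-3,7,11-trimethyldodeca-2,6,10-trien-1-yl pivalate | OC/C(C)=C/CC/C(C)=C/CC/C(C)=C/COC(=O)C(C)(C)C | intermediate
4 | (2E,6E,10E)-12-bromo-3,7,11-trimethyldodeca-2,6,10-trien-1-yl pivalate | BrC/C(C)=C/CC/C(C)=C/CC/C(C)=C/COC(=O)C(C)(C)C | intermediate
5 | tert-butyl acetate | CC(=O)OC(C)(C)C | starting material
6 | lithium enolate of tert-butyl acetate | [Li+].C=C([O-])OC(C)(C)C | intermediate (not isolated)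
7 | tert-butyl (4E,8E,12E)-4,8,12-trimethyl-14-(pivaloyloxy)tetradeca-4,8,12-trienoate | CC(C)(C)OC(=O)CC/C(C)=C/CC/C(C)=C/CC/C(C)=C/COC(=O)C(C)(C)C | intermediate
8 | tert-butyl (4R,5R,8E,12E)-4,5-epoxy-4,8,12-trimethyl-14-(pivaloyloxy)tetradeca-8,12-dienoate | CC(C)(C)OC(=O)CC[C@@]1(C)O[C@@H]1CC/C(C)=C/CC/C(C)=C/COC(=O)C(C)(C)C | intermediate (not isolated)
9 | tert-butyl (4E,8R,9R,12E)-8,9-epoxy-4,8,12-trimethyl-14-(pivaloyloxy)tetradeca-4,12-dienoate | CC(C)(C)OC(=O)CC/C(C)=C/CC[C@@]1(C)O[C@@H]1CC/C(C)=C/COC(=O)C(C)(C)C | intermediate (not isolated)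
10 | tert-butyl (4R,5R,8R,9R,12E)-4,5:8,9-diepoxy-4,8,12-trimethyl-14-(pivaloyloxy)tetradec-12-enoate | CC(C)(C)OC(=O)CC[C@@]1(C)O[C@@H]1CC[C@@]2(C)O[C@@H]2CC/C(C)=C/COC(=O)C(C)(C)C | intermediate
11 | (5S)-5-[(1R)-1-hydroxy-3-[(2R,3R)-2-methyl-3-[(3E)-3-methyl-5-(pivaloyloxy)pent-3-en-1-yl]oxiran-2-yl]propyl]-5-methyloxolan-2-one | O=C1CC[C@](C)(O1)[C@H](O)CC[C@@]2(C)O[C@@H]2CC/C(C)=C/COC(=O)C(C)(C)C | intermediate (not isolated)
12 | (5S)-5-[(2R,5S)-5-[(1R,4E)-1-hydroxy-4-methyl-6-(pivaloyloxy)hex-4-en-1-yl]-5-methyloxolan-2-yl]-5-methyloxolan-2-one | O=C1CC[C@](C)(O1)[C@H]2CC[C@](C)(O2)[C@H](O)CC/C(C)=C/COC(=O)C(C)(C)C | intermediate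
13 | dilithium lactolate from 12 (2-isopropyl-2-oxido-oxolane with C7 alkoxide; new ketal centre unassigned) | [Li+].[Li+].CC(C)C1([O-])CC[C@](C)(O1)[C@H]2CC[C@](C)(O2)[C@H]([O-])CC/C(C)=C/COC(=O)C(C)(C)C | intermediate (not isolated)
14 | (2E,6R)-6-hydroxy-6-[(2S,5R)-5-[(2S)-2-hydroxy-6-methyl-5-oxoheptan-2-yl]-2-methyloxolan-2-yl]-3-methylhex-2-en-1-yl pivalate | CC(C)C(=O)CC[C@](C)(O)[C@H]1CC[C@](C)(O1)[C@H](O)CC/C(C)=C/COC(=O)C(C)(C)C | intermediate
15 | (6S)-6-[(2R,5S)-5-[(1R,4E)-1,6-dihydroxy-4-methylhex-4-en-1-yl]-5-methyloxolan-2-yl]-6-hydroxy-2-methylheptan-3-one | CC(C)C(=O)CC[C@](C)(O)[C@H]1CC[C@](C)(O1)[C@H](O)CC/C(C)=C/CO | intermediate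
16 | (2E,6R)-6-hydroxy-6-[(2S,5R)-5-[(2S)-2-hydroxy-6-methyl-5-oxoheptan-2-yl]-2-methyloxolan-2-yl]-3-methylhex-2-enal | CC(C)C(=O)CC[C@](C)(O)[C@H]1CC[C@](C)(O1)[C@H](O)CC/C(C)=C/C=O | intermediate
17 | macrocyclic 1,2-diolate at C1/C2 of the 14-membered ring (new centres unassigned) | CC(C)C1([O-])CC[C@](C)(O)[C@H]2CC[C@](C)(O2)[C@H](O)CC/C(C)=C/C1[O-] | intermediate (not isolated)
18 | (1E,3E,7R,8S,11R,12S)-8,11-epoxycembra-1,3-diene-7,12-diol | O[C@@H]1CC/C(C)=C/C=C(/C(C)C)CC[C@](C)(O)[C@H]2CC[C@]1(C)O2 | intermediate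
19 | (1E,3E,7R,8S,11R,12S)-7-acetoxy-8,11-epoxycembra-1,3-dien-12-ol | CC(=O)O[C@@H]1CC/C(C)=C/C=C(/C(C)C)CC[C@](C)(O)[C@H]2CC[C@]1(C)O2 | target

**Step count and risks**

Total steps: 11. Longest linear sequence: 11 steps, from 1 to 19.

Three steps most likely to fail:

Step 10 (McMurry macrocyclisation). The risks are oligomerisation, a 1E/1Z mixture at the new alkene, and interference from ring–chain tautomerism of the γ-hydroxy ketone. Fallback, from 15 back to 18: Corey–Kim chlorination (N-chlorosuccinimide, Me2S, CH2Cl2, −20 °C) converts only the allylic primary alcohol of 15 into (6S)-6-[(2R,5S)-5-[(1R,4E)-6-chloro-1-hydroxy-4-methylhex-4-en-1-yl]-5-methyloxolan-2-yl]-6-hydroxy-2-methylheptan-3-one F1. Michaelis–Becker alkylation of Ph2P(O)H (Cs2CO3, Bu4NI cat., DMF, rt) turns it into the allylic diphenylphosphine oxide F2. KN(SiMe3)2 (3.5 equiv, THF, −78 °C to rt, 1 mM) then closes the ring by an intramolecular Horner–Wittig olefination of the isopropyl ketone by the phosphorus-stabilised allyl anion, giving diene diol 18 directly, and the route resumes at step 11.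

Step 5 (double Shi epoxidation). The risks are incomplete face selectivity, which gives diastereomers of 10, and some oxidation of the pivalate-bearing alkene. Fallback, from 3 back to 10: Sharpless asymmetric epoxidation of allylic alcohol 3 (Ti(OiPr)4, D-(−)-diethyl tartrate, tBuOOH, 4 Å sieves, CH2Cl2, −20 °C) sets the C11/C12 epoxide by hydroxyl direction, giving (2E,6E)-9-[(2R,3R)-3-(hydroxymethyl)-3-methyloxiran-2-yl]-3,7-dimethylnona-2,6-dien-1-yl pivalate F3. Tf2O and 2,6-lutidine (CH2Cl2, −78 °C) give the epoxy triflate F4, which alkylates enolate 6 (THF, −78 °C) at the primary carbon to give monoepoxide 8, now isolated. The chiral ketone then has to deliver only one epoxide (conditions of step 5), giving 10.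

Step 7 (mono-addition of iPrLi to the lactone). The risks are over-addition, reduction by β-hydride transfer, and attack on the pivalate. Fallback, from 4 back to 14: the isopropyl ketone is built in before the cascade. The kinetic lithium enolate of 3-methylbutan-2-one F5 (LiN(iPr)2, THF, −78 °C) is alkylated by bromide 4 to give (2E,6E,10E)-3,7,11,15-tetramethyl-14-oxohexadeca-2,6,10-trien-1-yl pivalate F6. Shi epoxidation as in step 5 gives the (6R,7R,10R,11R)-bis-epoxy ketone F7. Aqueous HClO4 (cat., THF/H2O, 0 °C) runs the same cascade with the ketone oxygen as the terminating nucleophile at C12 and water supplying the new carbonyl oxygen, giving hydroxy ketone 14 with the same inversions at C8 and C12; the route resumes at step 8.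

Further compounds
F1 | step 10 | (6S)-6-[(2R,5S)-5-[(1R,4E)-6-chloro-1-hydroxy-4-methylhex-4-en-1-yl]-5-methyloxolan-2-yl]-6-hydroxy-2-methylheptan-3-one | CC(C)C(=O)CC[C@](C)(O)[C@H]1CC[C@](C)(O1)[C@H](O)CC/C(C)=C/CCl
F2 | step 10 | (6S)-6-[(2R,5S)-5-[(1R,4E)-6-(diphenylphosphoryl)-1-hydroxy-4-methylhex-4-en-1-yl]-5-methyloxolan-2-yl]-6-hydroxy-2-methylheptan-3-one | CC(C)C(=O)CC[C@](C)(O)[C@H]1CC[C@](C)(O1)[C@H](O)CC/C(C)=C/CP(=O)(c1ccccc1)c1ccccc1
F3 | step 5 | (2E,6E)-9-[(2R,3R)-3-(hydroxymethyl)-3-methyloxiran-2-yl]-3,7-dimethylnona-2,6-dien-1-yl pivalate | OC[C@@]1(C)O[C@@H]1CC/C(C)=C/CC/C(C)=C/COC(=O)C(C)(C)C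
F4 | step 5 | (2E,6E)-3,7-dimethyl-9-[(2R,3R)-3-methyl-3-[(trifluoromethanesulfonyloxy)methyl]oxiran-2-yl]nona-2,6-dien-1-yl pivalate | FC(F)(F)S(=O)(=O)OC[C@@]1(C)O[C@@H]1CC/C(C)=C/CC/C(C)=C/COC(=O)C(C)(C)C
F5 | step 7 | lithium enolate of 3-methylbutan-2-one (kinetic, methyl side) | [Li+].C=C([O-])C(C)C
F6 | step 7 | (2E,6E,10E)-3,7,11,15-tetramethyl-14-oxohexadeca-2,6,10-trien-1-yl pivalate | CC(C)C(=O)CC/C(C)=C/CC/C(C)=C/CC/C(C)=C/COC(=O)C(C)(C)C
F7 | step 7 | (2E,6R,7R,10R,11R)-6,7:10,11-diepoxy-3,7,11,15-tetramethyl-14-oxohexadec-2-en-1-yl pivalate | CC(C)C(=O)CC[C@@]1(C)O[C@@H]1CC[C@@]2(C)O[C@@H]2CC/C(C)=C/COC(=O)C(C)(C)C
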